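**Retrosynthetic overview**

1. Locants: oxolan-2-one C2–C5. Ring A sits on the C4 benzyl group, ring B on the C3 benzyl group, ring C on the side chain C7''H(OH)–C8''H(ring B)–C9''H2OH. The last operations are global desilylation and lowering of C9'' from carboxyl to CH2OH (trichloroethyl ester → acid → BH3), which leaves the lactone untouched.
2. Key disconnection C7''–C8'': C8'' becomes the carbon of a rhodium-bound donor/acceptor carbene (an aryl diazoacetate on ring B of the finished dibenzylbutyrolactone). C7'' becomes the benzylic CH2 of bis-silylated vanillyl alcohol. One catalytic asymmetric intermolecular C–H insertion joins the halves, sets C7'' and C8'', and delivers O7'' already protected.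
3. Enabling feature: C8'' lies between arene ring B (donor) and C9'', a carbon that can be raised to the ester level (acceptor). C7'' is an oxygen-bearing benzylic carbon para to O4'' of ring C, so its C–H bonds are the most hydridic ones in either partner.
4. The diazo ester comes from the ring B aryl iodide and trichloroethyl diazoacetate (Pd). The iodide comes from trans-selective alkylation of the (R)-4-benzylbutyrolactone enolate with a benzyl bromide made from 5-iodovanillin.
5. Ring order: the three arenes are bought (dihydroferulic acid, 5-iodovanillin, vanillyl alcohol). The only ring made is the butyrolactone (step 5), whose C4 centre comes from an Evans alkylation.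

Key step: step 14

Abbreviations: TBS = tert-butyldimethylsilyl, TBSO = tert-butyldimethylsilyloxy, TCE = 2,2,2-trichloroethyl, Rh2(PTTL)4 = dirhodium tetrakis[N-phthaloyl-tert-leucinate].

Assumption: Rh2(PTTL)4 is taken, by analogy with its behaviour toward simple benzyl silyl ethers, to give the syn ester. The absolute sense is checked in a model run, and whichever catalyst enantiomer delivers the (2S,3S) isomer is used.

**Step 1**
Reactants: 1 3-(4-hydroxy-3-methoxyphenyl)propanoic acid (dihydroferulic acid)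
Product: 3 3-[4-(TBSO)-3-methoxyphenyl]propanoic acid, via bis-silylated acid 2 (not isolated)
Conditions: TBSCl (2.4 equiv), imidazole, DMF, rt; then AcOH/THF/H2O, rt
Reagents that add atoms: tert-butyldimethylsilyl chloride, CC(C)(C)[Si](C)(C)Cl
Why: Silyl protection, in which both acidic OH groups are silylated and the silyl ester, far more labile than the aryl silyl ether, is then hydrolysed selectively in the same flask.

**Step 2**
Reactants: 3 3-[4-(TBSO)-3-methoxyphenyl]propanoic acid; 4 (S)-4-benzyl-1,3-oxazolidin-2-one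
Product: 5 (S)-4-benzyl-3-{3-[4-(TBSO)-3-methoxyphenyl]propanoyl}-1,3-oxazolidin-2-one
Conditions: DCC, DMAP (cat.), CH2Cl2, 0 °C → rt
Reagents that add atoms: none
Why: Steglich-type carbodiimide N-acylation of the oxazolidinone with DMAP as acyl-transfer catalyst installs the auxiliary without touching the aryl silyl ether.

**Step 3**
Reactants: 5 (S)-4-benzyl-3-{3-[4-(TBSO)-3-methoxyphenyl]propanoyl}-1,3-oxazolidin-2-one
Product: 7 tert-butyl (3R)-4-[(4S)-4-benzyl-2-oxo-1,3-oxazolidin-3-yl]-3-[4-(TBSO)-3-methoxybenzyl]-4-oxobutanoate, via sodium Z-enolate 6 (not isolated)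
Conditions: NaHMDS, THF, −78 °C; BrCH2CO2t-Bu, −78 → −40 °C
Reagents that add atoms: tert-butyl bromoacetate, CC(C)(C)OC(=O)CBr
Why: Evans asymmetric alkylation, in which the sodium-chelated Z-enolate 6 is attacked by the bromoacetate on the face opposite the benzyl group of the auxiliary, which sets the future lactone C4 as (R).

**Step 4**
Reactants: 7 tert-butyl (3R)-4-[(4S)-4-benzyl-2-oxo-1,3-oxazolidin-3-yl]-3-[4-(TBSO)-3-methoxybenzyl]-4-oxobutanoate
Product: 8 tert-butyl (3R)-4-hydroxy-3-[4-(TBSO)-3-methoxybenzyl]butanoate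
Conditions: LiBH4, MeOH (1 equiv), THF, 0 °C
Reagents that add atoms: none
Why: Reductive cleavage of the N-acyl oxazolidinone, in which LiBH4 attacks the exocyclic imide carbonyl much faster than the hindered tert-butyl ester and the stereocentre is not disturbed.

**Step 5**
Reactants: 8 tert-butyl (3R)-4-hydroxy-3-[4-(TBSO)-3-methoxybenzyl]butanoate
Product: 10 (4R)-4-[4-(TBSO)-3-methoxybenzyl]oxolan-2-one, via hydroxy acid 9 (not isolated)
Conditions: TFA/CH2Cl2 (1:4), 0 °C → rt
Reagents that add atoms: none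
Why: Acidolysis of the tert-butyl ester (E1 loss of isobutene) and spontaneous 5-exo-trig lactonisation of the gamma-hydroxy acid 9 close the butyrolactone ring, while the aryl silyl ether tolerates TFA.

**Step 6**
Reactants: 11 5-iodovanillin (4-hydroxy-3-iodo-5-methoxybenzaldehyde)
Product: 12 4-(TBSO)-3-iodo-5-methoxybenzaldehyde
Conditions: TBSCl, imidazole, DMF, rt
Reagents that add atoms: tert-butyldimethylsilyl chloride, CC(C)(C)[Si](C)(C)Cl
Why: Silyl protection of the acidic phenol, a silyl group being chosen because it offers the later carbene no C–H bond in a 1,5-relationship.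

**Step 7**
Reactants: 12 4-(TBSO)-3-iodo-5-methoxybenzaldehyde
Product: 13 [4-(TBSO)-3-iodo-5-methoxyphenyl]methanol
Conditions: NaBH4, THF/EtOH, −10 °C
Reagents that add atoms: none
Why: Borohydride reduction of the aldehyde, run cold and short so that the silyl ether para to the carbonyl group is not solvolysed.

**Step 8**
Reactants: 13 [4-(TBSO)-3-iodo-5-methoxyphenyl]methanol
Product: 14 4-(TBSO)-3-iodo-5-methoxybenzyl bromide
Conditions: CBr4, PPh3, CH2Cl2, 0 °C
Reagents that add atoms: carbon tetrabromide, BrC(Br)(Br)Br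
Why: Appel reaction, a neutral SN2 bromination of the primary benzylic alcohol through its alkoxyphosphonium salt that avoids the acid which would cleave the silyl ether.

**Step 9**
Reactants: 10 (4R)-4-[4-(TBSO)-3-methoxybenzyl]oxolan-2-one; 14 4-(TBSO)-3-iodo-5-methoxybenzyl bromide
Product: 16 (3R,4R)-3-[4-(TBSO)-3-iodo-5-methoxybenzyl]-4-[4-(TBSO)-3-methoxybenzyl]oxolan-2-one, via lithium enolate 15 (not isolated)
Conditions: LiHMDS, THF, −78 °C; then 14, DMPU, −78 → −30 °C
Reagents that add atoms: none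
Why: Lactone enolate alkylation (SN2), in which bromide 14 approaches the planar enolate 15 anti to the C4 benzyl group and so sets C3 as (R) in the trans lactone, which is also the thermodynamically preferred isomer.

**Step 10**
Reactants: 17 2,2,2-trichloroethanol
Product: 18 2,2,2-trichloroethyl bromoacetate
Conditions: BrCH2COBr, NaHCO3, MeCN, 0 °C
Reagents that add atoms: bromoacetyl bromide, BrCC(=O)Br
Why: Esterification of the alcohol with an acyl bromide (Schotten–Baumann type) with NaHCO3 as acid scavenger.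

**Step 11**
Reactants: 18 2,2,2-trichloroethyl bromoacetate
Product: 19 2,2,2-trichloroethyl diazoacetate
Conditions: TsNHNHTs, DBU, THF, 0 °C
Reagents that add atoms: N,N'-ditosylhydrazine, Cc1ccc(cc1)S(=O)(=O)NNS(=O)(=O)c1ccc(C)cc1
Why: Diazo synthesis by the N,N'-ditosylhydrazine method, in which SN2 N-alkylation by the bromoacetate and two base-induced eliminations of p-toluenesulfinate (Bamford–Stevens type) leave the diazo group.

**Step 12**
Reactants: 16 (3R,4R)-3-[4-(TBSO)-3-iodo-5-methoxybenzyl]-4-[4-(TBSO)-3-methoxybenzyl]oxolan-2-one; 19 2,2,2-trichloroethyl diazoacetate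
Product: 20 2,2,2-trichloroethyl 2-diazo-2-[2-(TBSO)-3-methoxy-5-({(3R,4R)-4-[4-(TBSO)-3-methoxybenzyl]-2-oxooxolan-3-yl}methyl)phenyl]acetate
Conditions: Pd(PPh3)4 (5 mol %), Ag2CO3 (0.5 equiv), Et3N (1.3 equiv), toluene, rt, dark
Reagents that add atoms: none
Why: Palladium-catalysed cross-coupling of an aryl iodide with the C–H bond of an acceptor diazo compound, in which oxidative addition of zerovalent palladium into the C–I bond, base-assisted palladation of the diazo carbon and reductive elimination run at room temperature with the diazo group retained and the lactone and silyl ethers untouched.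

**Step 13**
Reactants: 21 vanillyl alcohol (4-(hydroxymethyl)-2-methoxyphenol)
Product: 22 bis-TBS ether of vanillyl alcohol (tert-butyl{[4-(TBSO)-3-methoxyphenyl]methoxy}dimethylsilane)
Conditions: TBSCl (2.5 equiv), imidazole, DMF, rt
Reagents that add atoms: tert-butyldimethylsilyl chloride, CC(C)(C)[Si](C)(C)Cl
Why: Exhaustive silylation provides at once the phenol protection and the silyl ether oxygen that activates the benzylic CH2 for step 14.

**Step 14**
Reactants: 20 2,2,2-trichloroethyl 2-diazo-2-[2-(TBSO)-3-methoxy-5-({(3R,4R)-4-[4-(TBSO)-3-methoxybenzyl]-2-oxooxolan-3-yl}methyl)phenyl]acetate; 22 bis-TBS ether of vanillyl alcohol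
Product: 24 2,2,2-trichloroethyl (2S,3S)-3-(TBSO)-3-[4-(TBSO)-3-methoxyphenyl]-2-[2-(TBSO)-3-methoxy-5-({(3R,4R)-4-[4-(TBSO)-3-methoxybenzyl]-2-oxooxolan-3-yl}methyl)phenyl]propanoate, via rhodium carbene 23 (not isolated)
Conditions: the enantiomer of Rh2(PTTL)4 (1 mol %) that gives the (2S,3S) ester, 22 (3 equiv), hexanes/CH2Cl2, 23 °C, 20 added over 3 h
Reagents that add atoms: none
Why: Loss of N2 from 20 at an axial site of the dirhodium tetracarboxylate gives the electrophilic donor/acceptor carbene 23, which inserts into one benzylic C–H bond of 22 through a concerted, asynchronous three-centre transition state with hydride-transfer character, so that the C7''–C8'' and C8''–H bonds form together. The closest known reaction type is the intermolecular enantioselective C–H insertion of aryldiazoacetates into benzyl and allyl silyl ethers, used as a catalytic surrogate of the syn aldol addition, and no ring is closed. C8'' is set by the catalyst, whose four N-phthaloyl-tert-leucinate ligands leave one face of the carbene open, and C7'' is set by the choice between the two enantiotopic hydrogens, made in the transition state that turns the aryl group of 22 away from the ligand wall and the silyloxy group away from the ester, which leads to the syn (2S,3S) isomer. Site selectivity is needed against the two ArCH2–CH groups, the lactone OCH2, the OCH3 groups and the silyl methyl groups, and it is secured because only the CH2 of 22 is at once alpha to an ether oxygen, para to an oxygen donor and unbranched, whereas the other sites are shielded by adjacent tertiary ring carbons, acyl-deactivated or primary, and 22 is used in excess. The trichloroethyl ester has no C–H bond electron-rich enough for the beta-lactone-forming insertion to which ortho-substituted aryldiazoacetates are prone, the silyl group on the ortho oxygen offers no 1,5-C–H bond (a benzyl or methoxymethyl ether would close a dihydrobenzofuran), and slow addition keeps carbene dimerisation down.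

**Step 15**
Reactants: 24 the TCE (2S,3S)-ester from step 14
Product: 25 (2S,3S)-3-(TBSO)-3-[4-(TBSO)-3-methoxyphenyl]-2-[2-(TBSO)-3-methoxy-5-({(3R,4R)-4-[4-(TBSO)-3-methoxybenzyl]-2-oxooxolan-3-yl}methyl)phenyl]propanoic acid
Conditions: Zn dust, AcOH/THF, rt
Reagents that add atoms: none
Why: Reductive fragmentation of the 2,2,2-trichloroethyl ester (zinc insertion into a C–Cl bond and beta-elimination of the carboxylate) frees the acid under conditions that touch neither the lactone, the silyl ethers nor the C8'' centre.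

**Step 16**
Reactants: 25 the (2S,3S)-acid from step 15
Product: 26 (3R,4R)-3-{4-(TBSO)-3-[(1S,2R)-1-(TBSO)-1-[4-(TBSO)-3-methoxyphenyl]-3-hydroxypropan-2-yl]-5-methoxybenzyl}-4-[4-(TBSO)-3-methoxybenzyl]oxolan-2-one
Conditions: BH3·THF (2 equiv), THF, 0 °C → rt; MeOH quench
Reagents that add atoms: none
Why: Chemoselective borane reduction, in which BH3 reacts with the free acid through an acyloxyborane far faster than with the lactone, so that only C9'' is lowered to CH2OH, without base and hence without epimerisation at C8''.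

**Step 17**
Reactants: 26 the tetrakis-TBS alcohol from step 16
Product: 27 (3R,4R)-3-{3-[(1S,2R)-1,3-dihydroxy-1-(4-hydroxy-3-methoxyphenyl)propan-2-yl]-4-hydroxy-5-methoxybenzyl}-4-(4-hydroxy-3-methoxybenzyl)oxolan-2-one (target)
Conditions: TBAF/AcOH (1:1, 6 equiv), THF, 0 °C → rt
Reagents that add atoms: none
Why: Fluoride-mediated desilylation of all four silyl ethers, with the acetic acid buffer keeping the phenols protonated and thereby suppressing para-quinone methide formation at C7'', ring closure to the dihydrobenzofuran and lactone opening.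

**Compound list**

1 | 3-(4-hydroxy-3-methoxyphenyl)propanoic acid | COc1cc(CCC(=O)O)ccc1O | starting material
2 | TBS 3-[4-(TBSO)-3-methoxyphenyl]propanoate | COc1cc(CCC(=O)O[Si](C)(C)C(C)(C)C)ccc1O[Si](C)(C)C(C)(C)C | intermediate
3 | 3-[4-(TBSO)-3-methoxyphenyl]propanoic acid | COc1cc(CCC(=O)O)ccc1O[Si](C)(C)C(C)(C)C | intermediate
4 | (S)-4-benzyl-1,3-oxazolidin-2-one | O=C1N[C@@H](Cc2ccccc2)CO1 | starting material
5 | (S)-4-benzyl-3-{3-[4-(TBSO)-3-methoxyphenyl]propanoyl}-1,3-oxazolidin-2-one | COc1cc(CCC(=O)N2[C@@H](Cc3ccccc3)COC2=O)ccc1O[Si](C)(C)C(C)(C)C | intermediate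
6 | sodium (Z)-enolate of 5 | [Na+].COc1cc(C/C=C(\[O-])N2[C@@H](Cc3ccccc3)COC2=O)ccc1O[Si](C)(C)C(C)(C)C | intermediate
7 | tert-butyl (3R)-4-[(4S)-4-benzyl-2-oxo-1,3-oxazolidin-3-yl]-3-[4-(TBSO)-3-methoxybenzyl]-4-oxobutanoate | COc1cc(C[C@H](CC(=O)OC(C)(C)C)C(=O)N2[C@@H](Cc3ccccc3)COC2=O)ccc1O[Si](C)(C)C(C)(C)C | intermediate
8 | tert-butyl (3R)-4-hydroxy-3-[4-(TBSO)-3-methoxybenzyl]butanoate | COc1cc(C[C@H](CC(=O)OC(C)(C)C)CO)ccc1O[Si](C)(C)C(C)(C)C | intermediate
9 | (3R)-4-hydroxy-3-[4-(TBSO)-3-methoxybenzyl]butanoic acid | COc1cc(C[C@H](CC(=O)O)CO)ccc1O[Si](C)(C)C(C)(C)C | intermediate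
10 | (4R)-4-[4-(TBSO)-3-methoxybenzyl]oxolan-2-one | COc1cc(C[C@H]2COC(=O)C2)ccc1O[Si](C)(C)C(C)(C)C | intermediate
11 | 5-iodovanillin | COc1cc(C=O)cc(I)c1O | starting material
12 | 4-(TBSO)-3-iodo-5-methoxybenzaldehyde | COc1cc(C=O)cc(I)c1O[Si](C)(C)C(C)(C)C | intermediate
13 | [4-(TBSO)-3-iodo-5-methoxyphenyl]methanol | COc1cc(CO)cc(I)c1O[Si](C)(C)C(C)(C)C | intermediate
14 | 4-(TBSO)-3-iodo-5-methoxybenzyl bromide | COc1cc(CBr)cc(I)c1O[Si](C)(C)C(C)(C)C | intermediate
15 | lithium enolate of 10 | [Li+].COc1cc(C[C@H]2COC([O-])=C2)ccc1O[Si](C)(C)C(C)(C)C | intermediate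
16 | (3R,4R)-3-[4-(TBSO)-3-iodo-5-methoxybenzyl]-4-[4-(TBSO)-3-methoxybenzyl]oxolan-2-one | COc1cc(C[C@H]2COC(=O)[C@@H]2Cc2cc(OC)c(O[Si](C)(C)C(C)(C)C)c(I)c2)ccc1O[Si](C)(C)C(C)(C)C | intermediate
17 | 2,2,2-trichloroethanol | OCC(Cl)(Cl)Cl | starting material
18 | 2,2,2-trichloroethyl bromoacetate | BrCC(=O)OCC(Cl)(Cl)Cl | intermediate
19 | 2,2,2-trichloroethyl diazoacetate | [N-]=[N+]=CC(=O)OCC(Cl)(Cl)Cl | intermediate
20 | TCE 2-diazo-2-[2-(TBSO)-3-methoxy-5-({(3R,4R)-4-[4-(TBSO)-3-methoxybenzyl]-2-oxooxolan-3-yl}methyl)phenyl]acetate | COc1cc(C[C@H]2COC(=O)[C@@H]2Cc2cc(OC)c(O[Si](C)(C)C(C)(C)C)c(C(=[N+]=[N-])C(=O)OCC(Cl)(Cl)Cl)c2)ccc1O[Si](C)(C)C(C)(C)C | intermediate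
21 | vanillyl alcohol | COc1cc(CO)ccc1O | starting material
22 | bis-TBS ether of vanillyl alcohol | COc1cc(CO[Si](C)(C)C(C)(C)C)ccc1O[Si](C)(C)C(C)(C)C | intermediate
23 | rhodium carbene from 20 (the Rh atom stands for the Rh2(PTTL)4 core) | COc1cc(C[C@H]2COC(=O)[C@@H]2Cc2cc(OC)c(O[Si](C)(C)C(C)(C)C)c(C(=[Rh])C(=O)OCC(Cl)(Cl)Cl)c2)ccc1O[Si](C)(C)C(C)(C)C | intermediate
24 | TCE (2S,3S)-3-(TBSO)-3-[4-(TBSO)-3-methoxyphenyl]-2-[2-(TBSO)-3-methoxy-5-({(3R,4R)-4-[4-(TBSO)-3-methoxybenzyl]-2-oxooxolan-3-yl}methyl)phenyl]propanoate | COc1cc(C[C@H]2COC(=O)[C@@H]2Cc2cc(OC)c(O[Si](C)(C)C(C)(C)C)c([C@H](C(=O)OCC(Cl)(Cl)Cl)[C@H](O[Si](C)(C)C(C)(C)C)c3ccc(O[Si](C)(C)C(C)(C)C)c(OC)c3)c2)ccc1O[Si](C)(C)C(C)(C)C | intermediate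
25 | the corresponding (2S,3S)-propanoic acid | COc1cc(C[C@H]2COC(=O)[C@@H]2Cc2cc(OC)c(O[Si](C)(C)C(C)(C)C)c([C@H](C(=O)O)[C@H](O[Si](C)(C)C(C)(C)C)c3ccc(O[Si](C)(C)C(C)(C)C)c(OC)c3)c2)ccc1O[Si](C)(C)C(C)(C)C | intermediate
26 | (3R,4R)-3-{4-(TBSO)-3-[(1S,2R)-1-(TBSO)-1-[4-(TBSO)-3-methoxyphenyl]-3-hydroxypropan-2-yl]-5-methoxybenzyl}-4-[4-(TBSO)-3-methoxybenzyl]oxolan-2-one | COc1cc(C[C@H]2COC(=O)[C@@H]2Cc2cc(OC)c(O[Si](C)(C)C(C)(C)C)c([C@H](CO)[C@H](O[Si](C)(C)C(C)(C)C)c3ccc(O[Si](C)(C)C(C)(C)C)c(OC)c3)c2)ccc1O[Si](C)(C)C(C)(C)C | intermediate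
27 | (3R,4R)-3-{3-[(1S,2R)-1,3-dihydroxy-1-(4-hydroxy-3-methoxyphenyl)propan-2-yl]-4-hydroxy-5-methoxybenzyl}-4-(4-hydroxy-3-methoxybenzyl)oxolan-2-one | COc1cc(C[C@H]2COC(=O)[C@@H]2Cc2cc(OC)c(O)c([C@H](CO)[C@H](O)c3ccc(O)c(OC)c3)c2)ccc1O | target

**Step count**

Total step count: 17. Longest linear sequence: 11 (steps 1–5, 9, 12, 14–17).

**Steps most likely to fail**

**1. Step 14.** The silyloxy group ortho to the carbene carbon crowds the approach of the secondary C–H bond. Carbene dimerisation, attack on OCH3 groups or on the electron-rich arenes could then take over, or the selection of carbene face and enantiotopic hydrogen could erode.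

The fallback forms the same C7''–C8'' bond by an Evans syn aldol addition. It sets out from 16 and comes back at 27.
- Iodide 16 is coupled with the Reformatsky reagent BrZnCH2CO2t-Bu (Pd(dba)2, P(t-Bu)3, THF, rt) to give the tert-butyl arylacetate F1.
- TFA/CH2Cl2 gives the arylacetic acid F2.
- DCC/DMAP with auxiliary 4 gives the N-arylacetyl oxazolidinone F3.
- Soft enolisation with Bu2BOTf/i-Pr2NEt (CH2Cl2, −78 °C) touches only the far more acidic imide.
- Addition of 4-(tert-butyldimethylsilyloxy)-3-methoxybenzaldehyde F4 (from vanillin and TBSCl) passes through the Zimmerman–Traxler chair of the Z-boron enolate and gives the syn aldol adduct F5.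
- NaBH4 in THF/H2O at 0 °C removes the auxiliary reductively beside the lactone and gives the tris-silylated diol F6.
- The conditions of step 17 convert F6 into 27.

**2. Step 12.** Oxidative addition and palladation at the C–I bond flanked by the silyloxy group may be slow. Zerovalent palladium would then decompose the diazo ester by carbene formation and dimerisation.

The fallback builds the arylacetate first and introduces the diazo group last. It sets out from 16 and comes back at 20.
- Iodide 16 is taken through the tert-butyl arylacetate F1 and the arylacetic acid F2 as described above.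
- F2 is esterified with 17 (DCC, DMAP, CH2Cl2) to the trichloroethyl arylacetate F7.
- A Regitz diazo transfer (p-acetamidobenzenesulfonyl azide, DBU, MeCN, 0 °C → rt) gives 20. It acts only on the arylacetate CH2, which is far more acidic than lactone C3–H.

**3. Step 16.** Acyloxyborane formation at the crowded carboxyl group may be slow enough for reduction of the lactone to catch up.

The fallback replaces the electrophilic reductant by acyl activation and a nucleophilic hydride. It sets out from 25 and comes back at 26.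
- Acid 25 is converted with isobutyl chloroformate and N-methylmorpholine (THF, −15 °C) into the mixed carbonic anhydride F8.
- F8 is reduced at once with NaBH4 in THF/H2O at 0 °C to 26, conditions under which a gamma-lactone reacts only slowly.

**Further compounds**

F1 | step 14 | tert-butyl arylacetate (CH2CO2t-Bu in place of the iodine of 16) | COc1cc(C[C@H]2COC(=O)[C@@H]2Cc2cc(OC)c(O[Si](C)(C)C(C)(C)C)c(CC(=O)OC(C)(C)C)c2)ccc1O[Si](C)(C)C(C)(C)C
F2 | step 14 | arylacetic acid (CH2CO2H in place of the iodine of 16) | COc1cc(C[C@H]2COC(=O)[C@@H]2Cc2cc(OC)c(O[Si](C)(C)C(C)(C)C)c(CC(=O)O)c2)ccc1O[Si](C)(C)C(C)(C)C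
F3 | step 14 | N-arylacetyl oxazolidinone from F2 and 4 | COc1cc(C[C@H]2COC(=O)[C@@H]2Cc2cc(OC)c(O[Si](C)(C)C(C)(C)C)c(CC(=O)N3[C@@H](Cc4ccccc4)COC3=O)c2)ccc1O[Si](C)(C)C(C)(C)C
F4 | step 14 | 4-(tert-butyldimethylsilyloxy)-3-methoxybenzaldehyde | COc1cc(C=O)ccc1O[Si](C)(C)C(C)(C)C
F5 | step 14 | syn aldol adduct, (2S,3S)-3-hydroxy imide | COc1cc(C[C@H]2COC(=O)[C@@H]2Cc2cc(OC)c(O[Si](C)(C)C(C)(C)C)c([C@H](C(=O)N3[C@@H](Cc4ccccc4)COC3=O)[C@H](O)c3ccc(O[Si](C)(C)C(C)(C)C)c(OC)c3)c2)ccc1O[Si](C)(C)C(C)(C)C
F6 | step 14 | tris-silylated diol, (1S,2R) side chain | COc1cc(C[C@H]2COC(=O)[C@@H]2Cc2cc(OC)c(O[Si](C)(C)C(C)(C)C)c([C@H](CO)[C@H](O)c3ccc(O[Si](C)(C)C(C)(C)C)c(OC)c3)c2)ccc1O[Si](C)(C)C(C)(C)C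
F7 | step 12 | trichloroethyl arylacetate | COc1cc(C[C@H]2COC(=O)[C@@H]2Cc2cc(OC)c(O[Si](C)(C)C(C)(C)C)c(CC(=O)OCC(Cl)(Cl)Cl)c2)ccc1O[Si](C)(C)C(C)(C)C
F8 | step 16 | mixed carbonic anhydride of 25 with isobutyl carbonate | COc1cc(C[C@H]2COC(=O)[C@@H]2Cc2cc(OC)c(O[Si](C)(C)C(C)(C)C)c([C@H](C(=O)OC(=O)OCC(C)C)[C@H](O[Si](C)(C)C(C)(C)C)c3ccc(O[Si](C)(C)C(C)(C)C)c(OC)c3)c2)ccc1O[Si](C)(C)C(C)(C)C
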